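Ring B is built, not bought: disconnecting its C1'–C2' and C5'–C6' bonds derives C2'–C3'–C4'–C5' from the chain of a 2-prenylacetoacetate, used as its 1-methoxy-1,3-bis(trimethylsilyloxy)diene, and C1'/C6' from a terminal alkyne already carrying the ring A aryl 1,2-dione. One cycloaddition–aromatization closes ring B, completes the skeleton and sets the acyl carbon C1' ortho to the C2' hydroxyl and para to the C4' hydroxyl. It exploits the fact that the O–C2'–C3'(prenyl)–C4'–O array of ring B is a disguised β-keto ester, so the prenyl group sits between the oxygens before any arene exists.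

Key step: step 6

Remark: ring B atoms are numbered C1' (the carbon bearing the dione) to C6'; racemic or geometrically mixed intermediates are carried as such, because every such element disappears when ring B aromatizes.

Step 1
Reactants: 1 2-bromo-5-methoxyphenol
Product: 2 1-bromo-4-methoxy-2-(methoxymethoxy)benzene
Conditions: MOMCl, i-Pr2NEt, CH2Cl2, 0 °C → rt
Reagents that add atoms: chloromethyl methyl ether, COCCl
Why: The phenol is O-alkylated by the reactive α-chloro ether under amine base (methoxymethyl ether formation, a Williamson-type alkylation), which installs a group that tolerates organolithium reagents, Grignard reagents and fluoride and is later removed by mild acid.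

Step 2
Reactants: 2 1-bromo-4-methoxy-2-(methoxymethoxy)benzene; 3 N,N'-dimethoxy-N,N'-dimethyloxamide; 4 ethynylmagnesium bromide
Product: 8 1-[4-methoxy-2-(methoxymethoxy)phenyl]but-3-yne-1,2-dione, via aryllithium 5 (not isolated), via lithium hemiaminal alkoxide 6 (not isolated), via mixed bis-hemiaminal dialkoxide 7 (not isolated)
Conditions: n-BuLi, THF, −78 °C; cannulated into 3 (1.1 equiv), THF, −78 °C; then 4 (THF solution, 2.5 equiv), −78 → 0 °C; inverse quench into cold 1 M aq. HCl/Et2O, 0 °C; short silica filtration, product kept cold and used the same day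
Reagents that add atoms: none
Why: Bromine–lithium exchange outpaces ortho-deprotonation at −78 °C, the aryllithium adds only once to the bis(N-methoxy-N-methyl)oxamide because the chelated tetrahedral adduct 6 does not collapse, the ethynyl Grignard reagent then converts the remaining amide in a second Weinreb ketone synthesis, and both carbonyls are released only in the cold acidic quench, which also protonates the liberated N,O-dimethylhydroxylamine so that it cannot add to the ynone.

Step 3
Reactants: 9 methyl acetoacetate; 10 prenyl bromide (1-bromo-3-methylbut-2-ene)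
Product: 12 methyl 2-acetyl-5-methylhex-4-enoate (methyl 2-prenylacetoacetate, racemic), via sodium enolate 11 (not isolated)
Conditions: NaH, THF, 0 °C; then 10 (0.9 equiv relative to 9), 0 °C → rt
Reagents that add atoms: none
Why: The sodium enolate of the β-keto ester is alkylated at its central carbon by the primary allylic bromide (SN2, acetoacetic ester alkylation), the slight excess of 9 limits dialkylation, and the racemic C2 stereocenter is erased in step 4.

Step 4
Reactants: 12 methyl 2-acetyl-5-methylhex-4-enoate
Product: 13 methyl 5-methyl-2-[1-(trimethylsilyloxy)ethylidene]hex-4-enoate (mixture of double-bond isomers)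
Conditions: TMSCl, Et3N, toluene, rt; filtration under argon, concentration
Reagents that add atoms: chlorotrimethylsilane, C[Si](C)(C)Cl
Why: Soft enolization of the β-keto ester by Et3N and O-silylation by TMSCl give the conjugated β-silyloxy enoate (silyl enol ether formation), the standard first stage of a bis-silyl dienol ether synthesis, and its double-bond geometry is irrelevant.

Step 5
Reactants: 13 methyl 5-methyl-2-[1-(trimethylsilyloxy)ethylidene]hex-4-enoate
Product: 15 1-methoxy-2-(3-methylbut-2-enyl)-1,3-bis(trimethylsilyloxy)buta-1,3-diene (ketene acetal geometry unassigned), via lithium dienolate 14 (not isolated)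
Conditions: LiN(i-Pr)2 (commercial solution), THF, −78 °C; then TMSCl, −78 °C → rt; hexane, filtration under argon; used crude
Reagents that add atoms: chlorotrimethylsilane, C[Si](C)(C)Cl
Why: The lithium amide removes a proton from the C4 methyl group of the vinylogous ester at −78 °C and the oxygen of the resulting dienolate 14 is silylated by TMSCl (kinetic γ-deprotonation and O-silylation), which gives the 1,3-dioxygenated diene that is handled with exclusion of moisture.

Step 6
Reactants: 8 1-[4-methoxy-2-(methoxymethoxy)phenyl]but-3-yne-1,2-dione; 15 1-methoxy-2-(3-methylbut-2-enyl)-1,3-bis(trimethylsilyloxy)buta-1,3-diene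
Product: 18 1-[2,4-dihydroxy-3-(3-methylbut-2-enyl)phenyl]-2-[4-methoxy-2-(methoxymethoxy)phenyl]ethane-1,2-dione, via silyl ketal cycloadduct 16 (not isolated), via dienone tautomer 17 (not isolated)
Conditions: 15 (1.5 equiv) added to 8, CH2Cl2, −78 °C → rt, no Lewis acid; then NH4F, MeOH, 0 °C → rt; pH 5 buffer work-up
Reagents that add atoms: none
Why: The electron-rich diene 15 attacks the unsubstituted alkyne terminus of ynone 8 with its CH2 terminus (bond C5'–C6') and its ketene acetal carbon then bonds to the internal alkyne carbon (bond C1'–C2'), either in a concerted but strongly asynchronous (4+2) cycloaddition or as a Mukaiyama–Michael addition followed by collapse of the allenolate onto the silyloxyallyl cation, giving the cyclohexa-1,4-diene ketal 16. The closest known reaction type is the Diels–Alder benzannulation of 1-alkoxy-1,3-bis(silyloxy)buta-1,3-dienes, 2-alkyl members included, with acetylenic ketones and esters, which delivers 2,4-dihydroxyaryl ketones and esters. Ring B is the only ring closed, by intermolecular (4+2) closure of a six-membered carbocycle, formally a 6-endo-trig closure in the stepwise limit. No stereocenter persists, because the ketal carbon of 16 and the ketene acetal geometry of 15 vanish when fluoride cleaves the O–Si bonds, the hemiketal expels methanol and dienone 17 enolizes to the arene. The step needs regioselectivity (acyl group ortho to the former ester carbon), secured by the matched polarization of the 1,3-dioxygenated diene and the ynone and by the prenyl group blocking the central diene carbon, and chemoselectivity for the alkyne over the dione carbonyls, secured by omitting any Lewis acid and by the hindered ring A ketone being deactivated by its electron-rich aryl group. Desilylation before any contact with acid makes methanol rather than silanol the leaving group, so that C2' ends as the free hydroxyl.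

Step 7
Reactants: 18 1-[2,4-dihydroxy-3-(3-methylbut-2-enyl)phenyl]-2-[4-methoxy-2-(methoxymethoxy)phenyl]ethane-1,2-dione
Product: 19 licoagrodione, 1-[2,4-dihydroxy-3-(3-methylbut-2-enyl)phenyl]-2-(2-hydroxy-4-methoxyphenyl)ethane-1,2-dione
Conditions: HCl (ca. 0.3 M) in MeOH, 0 °C → rt, monitored closely; NaHCO3 quench
Reagents that add atoms: none
Why: The aryl methoxymethyl ether is an acetal that dilute acid in methanol cleaves by acetal exchange to dimethoxymethane, assisted by the ortho carbonyl, while the low acid concentration, low temperature and short time should leave the prenyl group beside the free C4' hydroxyl uncyclized.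

Compound list
1 | 2-bromo-5-methoxyphenol | COc1ccc(Br)c(O)c1 | starting material
2 | 1-bromo-4-methoxy-2-(methoxymethoxy)benzene | COCOc1cc(OC)ccc1Br | intermediate
3 | N,N'-dimethoxy-N,N'-dimethyloxamide | CON(C)C(=O)C(=O)N(C)OC | starting material
4 | ethynylmagnesium bromide (THF solution) | C#C[Mg]Br | starting material
5 | 4-methoxy-2-(methoxymethoxy)phenyllithium (formed in the flask) | [Li]c1ccc(OC)cc1OCOC | intermediate
6 | lithium 1,2-bis[methoxy(methyl)amino]-1-[4-methoxy-2-(methoxymethoxy)phenyl]-2-oxoethan-1-olate (racemic, formed in the flask) | COCOc1cc(OC)ccc1C(O[Li])(N(C)OC)C(=O)N(C)OC | intermediate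
7 | mixed lithium/bromomagnesium 1,2-bis[methoxy(methyl)amino]-1-[4-methoxy-2-(methoxymethoxy)phenyl]but-3-yne-1,2-diolate (diastereomer mixture, formed in the flask) | COCOc1cc(OC)ccc1C(O[Li])(N(C)OC)C(O[Mg]Br)(C#C)N(C)OC | intermediate
8 | 1-[4-methoxy-2-(methoxymethoxy)phenyl]but-3-yne-1,2-dione | C#CC(=O)C(=O)c1ccc(OC)cc1OCOC | intermediate
9 | methyl acetoacetate | CC(=O)CC(=O)OC | starting material
10 | prenyl bromide (1-bromo-3-methylbut-2-ene) | CC(C)=CCBr | starting material
11 | sodium enolate of methyl acetoacetate (formed in the flask) | CC(O[Na])=CC(=O)OC | intermediate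
12 | methyl 2-acetyl-5-methylhex-4-enoate (racemic) | CC(=O)C(CC=C(C)C)C(=O)OC | intermediate
13 | methyl 5-methyl-2-[1-(trimethylsilyloxy)ethylidene]hex-4-enoate (mixture of double-bond isomers) | CC(O[Si](C)(C)C)=C(CC=C(C)C)C(=O)OC | intermediate
14 | lithium 1-methoxy-2-(3-methylbut-2-enyl)-3-(trimethylsilyloxy)buta-1,3-dien-1-olate (formed in the flask) | C=C(O[Si](C)(C)C)C(CC=C(C)C)=C(OC)O[Li] | intermediate
15 | 1-methoxy-2-(3-methylbut-2-enyl)-1,3-bis(trimethylsilyloxy)buta-1,3-diene (ketene acetal geometry unassigned) | C=C(O[Si](C)(C)C)C(CC=C(C)C)=C(OC)O[Si](C)(C)C | intermediate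
16 | 1-[6-methoxy-5-(3-methylbut-2-enyl)-4,6-bis(trimethylsilyloxy)cyclohexa-1,4-dien-1-yl]-2-[4-methoxy-2-(methoxymethoxy)phenyl]ethane-1,2-dione (racemic, formed in the flask) | COC1(O[Si](C)(C)C)C(CC=C(C)C)=C(O[Si](C)(C)C)CC=C1C(=O)C(=O)c1ccc(OC)cc1OCOC | intermediate
17 | 1-[4-hydroxy-5-(3-methylbut-2-enyl)-6-oxocyclohexa-1,4-dien-1-yl]-2-[4-methoxy-2-(methoxymethoxy)phenyl]ethane-1,2-dione (formed in the flask) | O=C1C(CC=C(C)C)=C(O)CC=C1C(=O)C(=O)c1ccc(OC)cc1OCOC | intermediate
18 | 1-[2,4-dihydroxy-3-(3-methylbut-2-enyl)phenyl]-2-[4-methoxy-2-(methoxymethoxy)phenyl]ethane-1,2-dione | COCOc1cc(OC)ccc1C(=O)C(=O)c1ccc(O)c(CC=C(C)C)c1O | intermediate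
19 | licoagrodione | COc1ccc(C(=O)C(=O)c2ccc(O)c(CC=C(C)C)c2O)c(O)c1 | target

Total step count: 7. Longest linear sequence: 5 steps (9 → 12 → 13 → 15 → 18 → 19); the ring A branch (1 → 2 → 8) joins at step 6.

Steps most likely to fail

Step 6. The silyl ketene acetal terminus of the diene may add to the very electrophilic central carbonyl of the dione (aldol-type addition or hetero-cycloaddition), or the Michael addition may stop without ring closure, so that the chemoselectivity for the alkyne is lost. The fallback carries the distal carbonyl one oxidation level lower, so that the dienophile is an ordinary α-silyloxy ynone of the well-documented class. It sets out from 2 and 3 and comes back at 18.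
- The mono-adduct 6 is made as in step 2 and quenched with cold aqueous acid instead of being treated with 4, giving N-methoxy-2-[4-methoxy-2-(methoxymethoxy)phenyl]-N-methyl-2-oxoacetamide F1.
- NaBH4 in MeOH at −20 °C reduces only the ketone and gives racemic 2-hydroxy-N-methoxy-2-[4-methoxy-2-(methoxymethoxy)phenyl]-N-methylacetamide F2.
- TBSCl and imidazole in DMF give the silyl ether 2-(tert-butyldimethylsilyloxy)-N-methoxy-2-[4-methoxy-2-(methoxymethoxy)phenyl]-N-methylacetamide F3.
- Ethynylmagnesium bromide 4 (THF, 0 °C, cold acidic quench) gives 1-(tert-butyldimethylsilyloxy)-1-[4-methoxy-2-(methoxymethoxy)phenyl]but-3-yn-2-one F4.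
- Cycloaddition of F4 with 15 (CH2Cl2 or toluene, rt to 50 °C) and NH4F/MeOH work-up should give 2-(tert-butyldimethylsilyloxy)-1-[2,4-dihydroxy-3-(3-methylbut-2-enyl)phenyl]-2-[4-methoxy-2-(methoxymethoxy)phenyl]ethan-1-one F5.
- Bu4NF buffered with AcOH in THF frees the benzoin 1-[2,4-dihydroxy-3-(3-methylbut-2-enyl)phenyl]-2-hydroxy-2-[4-methoxy-2-(methoxymethoxy)phenyl]ethan-1-one F6.
- MnO2 in CH2Cl2 at rt oxidizes the benzylic α-hydroxy ketone to the dione 18.

Step 2. The first tetrahedral intermediate may collapse before the Grignard reagent has reacted, so that the ethynyl nucleophile adds to the liberated aryl ketone. The liberated hydroxylamine may also add to the terminal ynedione, or the ynedione may oligomerize, during quench and isolation. The fallback separates the two additions by a redox detour; it sets out from 2 and 3 and comes back at 8.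
- The keto amide F1 and the hydroxy amide F2 are prepared as described above.
- Excess ethynylmagnesium bromide 4 (3.5 equiv, THF, 0 °C → rt; the first equivalent only deprotonates the hydroxyl) converts F2 into racemic 1-hydroxy-1-[4-methoxy-2-(methoxymethoxy)phenyl]but-3-yn-2-one F7.
- 1,1,1-Triacetoxy-1,1-dihydro-1,2-benziodoxol-3(1H)-one (DMP) with NaHCO3 in CH2Cl2 at 0 °C oxidizes the α-hydroxy ketone to 8 in an amine-free medium, from which 8 is taken directly into step 6.

Step 7. Acid may add the C4' hydroxyl (or methanol) across the prenyl double bond, so that chroman formation competes with acetal cleavage. The fallback carries the ring A hydroxyl as an allyl ether, which is removed without acid; it sets out from 1 and comes back at 19.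
- Allyl bromide and K2CO3 in acetone at reflux give 1-bromo-4-methoxy-2-(prop-2-enyloxy)benzene F8.
- The conditions of step 2 (3, then 4) give 1-[4-methoxy-2-(prop-2-enyloxy)phenyl]but-3-yne-1,2-dione F9.
- The conditions of step 6 with 15 give 1-[2,4-dihydroxy-3-(3-methylbut-2-enyl)phenyl]-2-[4-methoxy-2-(prop-2-enyloxy)phenyl]ethane-1,2-dione F10.
- Catalytic Pd(PPh3)4 (zerovalent palladium) with morpholine in THF at rt transfers the allyl group to the amine and gives 19.

Further compounds
F1 | step 6 | N-methoxy-2-[4-methoxy-2-(methoxymethoxy)phenyl]-N-methyl-2-oxoacetamide | CON(C)C(=O)C(=O)c1ccc(OC)cc1OCOC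
F2 | step 6 | 2-hydroxy-N-methoxy-2-[4-methoxy-2-(methoxymethoxy)phenyl]-N-methylacetamide (racemic) | CON(C)C(=O)C(O)c1ccc(OC)cc1OCOC
F3 | step 6 | 2-(tert-butyldimethylsilyloxy)-N-methoxy-2-[4-methoxy-2-(methoxymethoxy)phenyl]-N-methylacetamide (racemic) | CON(C)C(=O)C(O[Si](C)(C)C(C)(C)C)c1ccc(OC)cc1OCOC
F4 | step 6 | 1-(tert-butyldimethylsilyloxy)-1-[4-methoxy-2-(methoxymethoxy)phenyl]but-3-yn-2-one (racemic) | C#CC(=O)C(O[Si](C)(C)C(C)(C)C)c1ccc(OC)cc1OCOC
F5 | step 6 | 2-(tert-butyldimethylsilyloxy)-1-[2,4-dihydroxy-3-(3-methylbut-2-enyl)phenyl]-2-[4-methoxy-2-(methoxymethoxy)phenyl]ethan-1-one (racemic) | COCOc1cc(OC)ccc1C(O[Si](C)(C)C(C)(C)C)C(=O)c1ccc(O)c(CC=C(C)C)c1O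
F6 | step 6 | 1-[2,4-dihydroxy-3-(3-methylbut-2-enyl)phenyl]-2-hydroxy-2-[4-methoxy-2-(methoxymethoxy)phenyl]ethan-1-one (racemic) | COCOc1cc(OC)ccc1C(O)C(=O)c1ccc(O)c(CC=C(C)C)c1O
F7 | step 2 | 1-hydroxy-1-[4-methoxy-2-(methoxymethoxy)phenyl]but-3-yn-2-one (racemic) | C#CC(=O)C(O)c1ccc(OC)cc1OCOC
F8 | step 7 | 1-bromo-4-methoxy-2-(prop-2-enyloxy)benzene | C=CCOc1cc(OC)ccc1Br
F9 | step 7 | 1-[4-methoxy-2-(prop-2-enyloxy)phenyl]but-3-yne-1,2-dione | C#CC(=O)C(=O)c1ccc(OC)cc1OCC=C
F10 | step 7 | 1-[2,4-dihydroxy-3-(3-methylbut-2-enyl)phenyl]-2-[4-methoxy-2-(prop-2-enyloxy)phenyl]ethane-1,2-dione | C=CCOc1cc(OC)ccc1C(=O)C(=O)c1ccc(O)c(CC=C(C)C)c1O
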